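The benzo ring of the target is cut at C3a–C4 and C7–C7a. The four-carbon unit C4(Br)–C5H–C6H–C7(Br) is the carbon frame of 2,5-dibromothiophene, and the C3a–C7a edge shared with the five-membered ring (N1, C2, C3) is the C=C bond of a cyclic enecarbamate. In one operation, an inverse-demand Diels–Alder reaction of 2,5-dibromothiophene 1,1-dioxide with N-Boc-2,3-dihydropyrrole followed by loss of SO2 forms both bonds and closes the six-membered carbocycle with the bromines already at C4 and C7. The precursors are a symmetric, non-aromatic cyclic sulfone diene and a commercial five-membered enecarbamate. Two dehydrogenations, Boc removal and C3/C2 bromination finish the route.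

Key step: step 2

Remark: compounds 5 and 6 are racemic (one enantiomer is drawn); the endo orientation drawn for 5 is an assumption without consequence, since its bridgeheads end as sp2 carbons.
Remark: an N-acylindoline resists DDQ, so the second dehydrogenation is placed after Boc removal.

Step 1
Reactants: 1 2,5-dibromothiophene
Product: 3 2,5-dibromothiophene 1,1-dioxide, via 2,5-dibromothiophene 1-oxide 2 (not isolated)
Conditions: urea–hydrogen peroxide, (CF3CO)2O, MeCN, 0 °C → rt
Reagents that add atoms: urea–hydrogen peroxide, NC(N)=O.OO (source of both sulfone oxygens, transferred through trifluoroperacetic acid, OOC(=O)C(F)(F)F, generated in the flask)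
Why: Electrophilic S-oxidation of a thiophene by a peracid: trifluoroperacetic acid is electrophilic enough to oxidise the bromine-deactivated sulfur to the S-oxide 2, which is no longer aromatic and is therefore oxidised faster than 1, so the reaction runs on to sulfone 3, whose two α-bromines slow the Diels–Alder dimerisation typical of unsubstituted thiophene dioxides.

Step 2
Reactants: 3 2,5-dibromothiophene 1,1-dioxide; 4 tert-butyl 2,3-dihydro-1H-pyrrole-1-carboxylate
Product: 6 tert-butyl cis-4,7-dibromo-2,3,3a,7a-tetrahydro-1H-indole-1-carboxylate, via SO2-bridged cycloadduct 5 (not isolated)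
Conditions: 4 (3 equiv), NaHCO3 (solid), CH2Cl2, rt → 40 °C, N2 sweep; filtration through Et3N-washed silica, used directly
Reagents that add atoms: none
Why: The electron-rich C4=C5 bond of enecarbamate 4 (high HOMO) adds across C2 and C5 of the non-aromatic, electron-poor sulfone diene 3 (low LUMO) in a concerted but asynchronous suprafacial [4+2] cycloaddition, and the strained 7-thiabicyclo[2.2.1]heptene dioxide 5 then expels SO2 in a thermally allowed retro-cheletropic step to unveil the 1,3-diene of 6. The closest known reaction type is the inverse-electron-demand Diels–Alder annulation of halogenated thiophene 1,1-dioxides with enol ethers, enamines and cycloalkenes with spontaneous SO2 extrusion, applied here to a cyclic enecarbamate. The six-membered carbocycle is closed by the intermolecular [4+2] cycloaddition itself, which forms C3a–C4 and C7–C7a in one event, the cheletropic step only removing the sulfur bridge. The new stereocentres C3a and C7a come out cis because both bonds form on one face of the ring-constrained cis alkene, and the endo or exo orientation of 5 is of no consequence since its bridgeheads become sp2 carbons. Regioselectivity is not needed because 3 is symmetric; the selectivity that matters is cross-addition over self-dimerisation of 3, secured by the two α-bromines, which encumber the C2/C5 termini of the dioxide, and by the excess of 4. The Boc group keeps nitrogen a poor leaving group, so that under buffered, acid-free conditions 6 should not aromatise by C7a–N cleavage, and both bromines sit on sp2 carbons and cannot be lost as HBr.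

Step 3
Reactants: 6 tert-butyl cis-4,7-dibromo-2,3,3a,7a-tetrahydro-1H-indole-1-carboxylate
Product: 7 tert-butyl 4,7-dibromoindoline-1-carboxylate
Conditions: DDQ (1.1 equiv), toluene, 0 °C → rt
Reagents that add atoms: none
Why: DDQ dehydrogenation (aromatisation of a cyclohexa-1,3-diene): hydride abstraction from C7a, which is allylic and α to the carbamate nitrogen, followed by loss of the C3a proton should form the benzene ring under non-basic conditions, which removes both stereocentres as intended, leaves the C–Br bonds untouched and stops at the indoline because the acylated nitrogen no longer assists hydride loss from C2.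

Step 4
Reactants: 7 tert-butyl 4,7-dibromoindoline-1-carboxylate
Product: 8 4,7-dibromoindoline
Conditions: CF3CO2H, CH2Cl2, 0 °C → rt; then aq NaHCO3
Reagents that add atoms: none
Why: Acidolytic Boc cleavage: protonation of the carbamate, loss of the tert-butyl cation as 2-methylpropene and decarboxylation free the indoline nitrogen, while the aryl bromides are inert to trifluoroacetic acid.

Step 5
Reactants: 8 4,7-dibromoindoline
Product: 9 4,7-dibromo-1H-indole
Conditions: DDQ (1.05 equiv), CH2Cl2, 0 °C → rt
Reagents that add atoms: none
Why: DDQ dehydrogenation of an indoline to an indole: with the nitrogen lone pair free again, hydride abstraction from C2 should give a 3H-indolium ion that loses the C3 proton to form the aromatic pyrrole ring, and the electron-poor dibromoindole is not expected to be oxidised further at this temperature.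

Step 6
Reactants: 9 4,7-dibromo-1H-indole
Product: 11 2,3,4,7-tetrabromo-1H-indole, via 3,4,7-tribromo-1H-indole 10 (not isolated)
Conditions: NBS (2.1 equiv), dry THF, −78 °C → rt, dark
Reagents that add atoms: N-bromosuccinimide, O=C1CCC(=O)N1Br
Why: Electrophilic aromatic substitution with NBS: the first equivalent should brominate C3, the most nucleophilic position of the indole, and the second C2 of tribromide 10 (directly or by attack at C3 and 1,2-bromine shift), while the benzo ring, which already carries two deactivating bromines, stays untouched.

Compound list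
1 | 2,5-dibromothiophene | Brc1ccc(Br)s1 | starting material
2 | 2,5-dibromothiophene 1-oxide | O=S1C(Br)=CC=C1Br | intermediate (not isolated)
3 | 2,5-dibromothiophene 1,1-dioxide | O=S1(=O)C(Br)=CC=C1Br | intermediate
4 | tert-butyl 2,3-dihydro-1H-pyrrole-1-carboxylate | CC(C)(C)OC(=O)N1CCC=C1 | starting material
5 | tert-butyl 4,7-dibromo-2,3,3a,4,7,7a-hexahydro-4,7-epithioindole-1-carboxylate S,S-dioxide (racemic, cis ring fusion, pyrrolidine ring endo, that is anti to the SO2 bridge) | CC(C)(C)OC(=O)N1CC[C@H]2[C@@H]1[C@@]3(Br)C=C[C@]2(Br)S3(=O)=O | intermediate (not isolated)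
6 | tert-butyl cis-4,7-dibromo-2,3,3a,7a-tetrahydro-1H-indole-1-carboxylate (racemic) | CC(C)(C)OC(=O)N1CC[C@@H]2C(Br)=CC=C(Br)[C@H]12 | intermediate
7 | tert-butyl 4,7-dibromoindoline-1-carboxylate | CC(C)(C)OC(=O)N1CCc2c(Br)ccc(Br)c12 | intermediate
8 | 4,7-dibromoindoline | Brc1ccc(Br)c2c1CCN2 | intermediate
9 | 4,7-dibromo-1H-indole | Brc1ccc(Br)c2[nH]ccc12 | intermediate
10 | 3,4,7-tribromo-1H-indole | Brc1c[nH]c2c(Br)ccc(Br)c12 | intermediate (not isolated)
11 | 2,3,4,7-tetrabromo-1H-indole | Brc1[nH]c2c(Br)ccc(Br)c2c1Br | target

Total step count: 6. Longest linear sequence: 6 steps (1 → 11); enecarbamate 4 is commercial and enters at step 2.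

Steps most likely to fail

Step 2. The cross-cycloaddition may be too slow, so that 3 is lost to self-dimerisation or decomposition and the acid-sensitive enecarbamate 4 is consumed by acid formed from SO2 and adventitious water. The fallback sets out from 3 and replaces 4 by a far more nucleophilic silyl ketene N,O-acetal that carries its own leaving group. Commercial tert-butyl 2-oxopyrrolidine-1-carboxylate would be O-silylated (LiN(SiMe3)2, t-BuMe2SiCl, THF, −78 °C) to tert-butyl 5-[(tert-butyldimethylsilyl)oxy]-2,3-dihydro-1H-pyrrole-1-carboxylate F1. Cycloaddition of F1 with 3 should give tert-butyl 4,7-dibromo-7a-[(tert-butyldimethylsilyl)oxy]-2,3,3a,4,7,7a-hexahydro-4,7-epithioindole-1-carboxylate S,S-dioxide F2, which loses SO2 to tert-butyl 4,7-dibromo-7a-[(tert-butyldimethylsilyl)oxy]-2,3,3a,7a-tetrahydro-1H-indole-1-carboxylate F3. A trace of acid should ionise the N,O-acetal of F3 to an N-acyliminium ion, which loses the C3a proton. The benzene ring then forms by elimination of silanol instead of by oxidation, and the route is rejoined at 7 without passing through 6.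

Step 3. Before or during the oxidation, 6 may aromatise the wrong way, by β-elimination of the carbamate nitrogen from C7a together with the C3a hydrogen, which opens the five-membered ring. The fallback sets out from 4 (and uses 3) and moves the leaving group to C3a, so that aromatisation becomes loss of HBr and ring opening is impossible. Electrophilic bromination of 4 at the β-carbon (NBS, CH2Cl2, −78 °C, then Et3N) should give tert-butyl 4-bromo-2,3-dihydro-1H-pyrrole-1-carboxylate F4. Its cycloaddition with 3 (NaHCO3, toluene, heating, since the bromine lowers the nucleophilicity of the alkene) should give tert-butyl 3a,4,7-tribromo-2,3,3a,4,7,7a-hexahydro-4,7-epithioindole-1-carboxylate S,S-dioxide F5 and, after SO2 loss, tert-butyl 3a,4,7-tribromo-2,3,3a,7a-tetrahydro-1H-indole-1-carboxylate F6. In F6, C3a bears no hydrogen; ionisation of the tertiary, allylic C3a–Br bond and loss of the C7a proton should give 7 directly, where the route is rejoined.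

Step 6. The labile 3-bromoindole stage may be over-oxidised (attack of water or further NBS on the bromoindolenine, leading to oxindole-type products), or the second bromination at the deactivated C2 may remain incomplete. The fallback sets out from 9 and introduces the C2 bromine through the lactam. Pyridinium tribromide (3 equiv) in t-BuOH/H2O should convert 9 into 3,3,4,7-tetrabromoindolin-2-one F7. Zn in AcOH at rt would remove the two aliphatic bromines to give 4,7-dibromoindolin-2-one F8. POBr3 with imidazole in 1,2-dichloroethane at reflux (bromodehydroxylation of the lactim) should give 2,4,7-tribromo-1H-indole F9. One equivalent of NBS in THF would then brominate the free C3 position and rejoin the route at 11.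

Further compounds
F1 | step 2 | tert-butyl 5-[(tert-butyldimethylsilyl)oxy]-2,3-dihydro-1H-pyrrole-1-carboxylate | CC(C)(C)OC(=O)N1CCC=C1O[Si](C)(C)C(C)(C)C
F2 | step 2 | tert-butyl 4,7-dibromo-7a-[(tert-butyldimethylsilyl)oxy]-2,3,3a,4,7,7a-hexahydro-4,7-epithioindole-1-carboxylate S,S-dioxide (racemic, one diastereomer drawn) | CC(C)(C)OC(=O)N1CC[C@H]2[C@]1(O[Si](C)(C)C(C)(C)C)[C@@]3(Br)C=C[C@]2(Br)S3(=O)=O
F3 | step 2 | tert-butyl 4,7-dibromo-7a-[(tert-butyldimethylsilyl)oxy]-2,3,3a,7a-tetrahydro-1H-indole-1-carboxylate (racemic) | CC(C)(C)OC(=O)N1CC[C@@H]2C(Br)=CC=C(Br)[C@]12O[Si](C)(C)C(C)(C)C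
F4 | step 3 | tert-butyl 4-bromo-2,3-dihydro-1H-pyrrole-1-carboxylate | CC(C)(C)OC(=O)N1CCC(Br)=C1
F5 | step 3 | tert-butyl 3a,4,7-tribromo-2,3,3a,4,7,7a-hexahydro-4,7-epithioindole-1-carboxylate S,S-dioxide (racemic, one diastereomer drawn) | CC(C)(C)OC(=O)N1CC[C@@]2(Br)[C@@H]1[C@@]3(Br)C=C[C@]2(Br)S3(=O)=O
F6 | step 3 | tert-butyl 3a,4,7-tribromo-2,3,3a,7a-tetrahydro-1H-indole-1-carboxylate (racemic, cis) | CC(C)(C)OC(=O)N1CC[C@]2(Br)C(Br)=CC=C(Br)[C@H]12
F7 | step 6 | 3,3,4,7-tetrabromoindolin-2-one | O=C1Nc2c(Br)ccc(Br)c2C1(Br)Br
F8 | step 6 | 4,7-dibromoindolin-2-one | O=C1Cc2c(Br)ccc(Br)c2N1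
F9 | step 6 | 2,4,7-tribromo-1H-indole | Brc1cc2c(Br)ccc(Br)c2[nH]1
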